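**Retrosynthetic overview**
1. The ring is made last: both ring bonds at the acyl-bearing carbon C2 are cut (retro-Dieckmann, retro crossed Claisen) to give (E)-heptadec-15-en-2-one and a five-carbon (S)-2-oxyglutarate unit held as its γ-lactone ethyl ester.
2. Key disconnection: C5–C6 (carbinol carbon to its CH2 neighbour) gives a propanoate β-anion (zinc/titanium homoenolate) plus ethyl glyoxylate. Two normally electrophilic carbons are joined, and a chiral Ti catalyst sets the only stereocentre in this step.
3. The methyl ketone comes from acetylacetone (masked acetone enolate) and (E)-14-bromotetradec-2-ene, itself from B-alkyl Suzuki coupling of 11-bromoundec-1-ene with (E)-1-bromopropene (E geometry bought in).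
4. Ring order: a temporary γ-lactone (step 3), then the cyclohexane-1,3-dione ring (step 4), which consumes the lactone.

Assumption: the given SMILES is one enol tautomer of (4S)-2-[(E)-hexadec-14-enoyl]-4-hydroxycyclohexane-1,3-dione; ring numbering follows the drawn enone (C1 ketone, C2 acyl-bearing, C3 enol carbon, C6 carbinol, S).

**Step 1**
Reactants: 1 11-bromoundec-1-ene; 2 (E)-1-bromoprop-1-ene
Product: 4 (E)-14-bromotetradec-2-ene, via alkyl-9-BBN 3 (not isolated)
Conditions: 9-BBN (1.1 equiv), THF, 0 °C → rt; then 2 (1.5 equiv), PdCl2(dppf) (3 mol%), 3 M aq K3PO4, DMF, 50 °C, sealed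
Reagents that add atoms: none
Why: Anti-Markovnikov hydroboration of the terminal alkene followed by B-alkyl Suzuki–Miyaura coupling with the alkenyl bromide proceeds with retention of the E geometry, and the primary alkyl bromide is inert to Pd(dppf) under these conditions.

**Step 2**
Reactants: 4 (E)-14-bromotetradec-2-ene; 5 pentane-2,4-dione
Product: 7 (E)-heptadec-15-en-2-one, via 3-alkylpentanedione 6 (not isolated)
Conditions: K2CO3 (1.2 equiv), NaI (10 mol%), EtOH, reflux, 24 h
Reagents that add atoms: none
Why: SN2 C-alkylation of the acetylacetone enolate followed by in situ ethanolic retro-Claisen deacetylation (alkylation–cleavage methyl ketone synthesis) gives the methyl ketone and leaves the remote E-alkene untouched.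

**Step 3**
Reactants: 8 (1-ethoxycyclopropoxy)trimethylsilane; 9 ethyl glyoxylate
Product: 12 ethyl (2S)-5-oxooxolane-2-carboxylate, via zinc homoenolate 10 (not isolated), via hydroxy diester 11 (not isolated)
Conditions: 8 (3 equiv), ZnCl2 (1.5 equiv), Et2O, rt, then Me3SiCl and Et2O removed in vacuo; toluene, Ti(OiPr)4 (1.2 equiv), (1R,2R)-1,2-bis(trifluoromethanesulfonamido)cyclohexane (8 mol%), freshly distilled 9 (1 equiv), −30 °C; 1 M HCl; TsOH (cat.), toluene, 80 °C
Reagents that add atoms: none
Why: Proposed new method: ZnCl2 ring-opening of the siloxycyclopropane gives the internally chelated zinc homoenolate (Nakamura–Kuwajima), which is inert to the aldehyde until it transmetalates to the chiral Ti(bis-sulfonamide) complex, which delivers the β-carbon (a reversed-polarity d3 homoenolate) to the Si face of the Ti-bound glyoxylate to set the (S)-carbinol before acid lactonises the γ-hydroxy ester; the closest known reaction type is the Ti(OiPr)4/bis(sulfonamide)-catalysed enantioselective addition of ester-functionalised dialkylzincs to aldehydes (homoaldol addition).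

**Step 4**
Reactants: 7 (E)-heptadec-15-en-2-one; 12 ethyl (2S)-5-oxooxolane-2-carboxylate
Product: 16 (6S)-2-[(14E)-hexadec-14-enoyl]-3,6-dihydroxycyclohex-2-en-1-one, via lithium enolate 13 (not isolated), via diketo lactone 14 (not isolated), via hydroxy diketo ester 15 (not isolated)
Conditions: 7 (2 equiv), LDA (2 equiv), THF, −78 °C; 12 (1 equiv), −78 → 0 °C; EtOH, 50 °C; cold 1 M HCl (excess 7 recovered)
Reagents that add atoms: none
Why: Crossed Claisen acylation of the kinetic methyl-side lithium enolate by the activated α-acyloxy ester gives the β-diketonate, whose central carbon then closes the six-membered ring on the γ-carboxyl (Dieckmann-type, after the liberated ethoxide opens the lactone), driven by formation of the stable triketonate, and the stereocentre is not deprotonated because its neighbouring carbonyl sits in an enolate from the first acylation onward.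

**Compound list**
1 | 11-bromoundec-1-ene | C=CCCCCCCCCCBr | starting material
2 | (E)-1-bromoprop-1-ene | C/C=C/Br | starting material
3 | 9-(11-bromoundecyl)-9-borabicyclo[3.3.1]nonane | BrCCCCCCCCCCCB1C2CCCC1CCC2 | intermediate
4 | (E)-14-bromotetradec-2-ene | C/C=C/CCCCCCCCCCCBr | intermediate
5 | pentane-2,4-dione | CC(=O)CC(C)=O | starting material
6 | 3-[(12E)-tetradec-12-en-1-yl]pentane-2,4-dione | C/C=C/CCCCCCCCCCCC(C(C)=O)C(C)=O | intermediate
7 | (E)-heptadec-15-en-2-one | C/C=C/CCCCCCCCCCCCC(C)=O | intermediate
8 | (1-ethoxycyclopropoxy)trimethylsilane | CCOC1(CC1)O[Si](C)(C)C | starting material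
9 | ethyl glyoxylate | CCOC(=O)C=O | starting material
10 | bis(3-ethoxy-3-oxopropyl)zinc | CCOC(=O)CC[Zn]CCC(=O)OCC | intermediate
11 | diethyl (2S)-2-hydroxypentanedioate | CCOC(=O)[C@@H](O)CCC(=O)OCC | intermediate
12 | ethyl (2S)-5-oxooxolane-2-carboxylate | CCOC(=O)[C@@H]1CCC(=O)O1 | intermediate
13 | lithium (15E)-heptadeca-1,15-dien-2-olate | C/C=C/CCCCCCCCCCCCC(=C)O[Li] | intermediate
14 | (5S)-5-[(16E)-3-oxooctadec-16-enoyl]oxolan-2-one | C/C=C/CCCCCCCCCCCCC(=O)CC(=O)[C@@H]1CCC(=O)O1 | intermediate
15 | ethyl (4S,20E)-4-hydroxy-5,7-dioxodocos-20-enoate | C/C=C/CCCCCCCCCCCCC(=O)CC(=O)[C@@H](O)CCC(=O)OCC | intermediate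
16 | (6S)-2-[(14E)-hexadec-14-enoyl]-3,6-dihydroxycyclohex-2-en-1-one | C/C=C/CCCCCCCCCCCCC(=O)C1=C(O)CC[C@H](O)C1=O | target

**Totals**
Total step count: 4. Longest linear sequence: 3 (steps 1, 2, 4); step 3 is a one-step convergent branch.

**Steps most likely to fail**

Step 3 (highest risk). Glyoxylate is very electrophilic and chelating, so a racemic background addition through achiral titanium species may erode the ee, and the facial sense is assigned only by analogy with simple aldehydes (the antipodal ligand is used if it proves reversed). The fallback sets out from 10 and returns at 11. Palladium-catalysed acylation of the zinc homoenolate with ethyl chlorooxoacetate (PdCl2(PPh3)2 cat., Et2O) gives diethyl 2-oxopentanedioate F1. The ketone is then hydrogenated enantioselectively over cinchonine-modified Pt/Al2O3 (H2, AcOH/toluene, Orito-type) to 11, which is lactonised to 12 as in step 3. The homoenolate still makes the C5–C6 bond, but the stereocentre now comes from asymmetric ketone reduction.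

Step 4. The ketone enolate may deprotonate 12 at the stereocentre before it acylates, and the second ring closure may stall. If stalled material survives to the acidic work-up, the free α'-hydroxy diketone 15 can cyclodehydrate to a furanone. The fallback sets out from 12 and returns at 14, which is now isolated. Aqueous HCl hydrolysis with relactonisation gives (2S)-5-oxooxolane-2-carboxylic acid F2. DCC and 1H-benzotriazole convert it to 1-[(2S)-5-oxooxolane-2-carbonyl]-1H-benzotriazole F3. Soft enolisation of 7 (1 equiv, MgBr2·OEt2, i-Pr2NEt, CH2Cl2, rt) then C-acylates it with F3 to give 14 without strong base. Compound 14 is closed to 16 with NaOEt/EtOH at 50 °C, as in the second stage of step 4.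

Step 2. Alkylation–cleavage of acetylacetone typically gives only moderate yields (O-alkylation, dialkylation, incomplete deacetylation). The fallback sets out from 4 and returns at 7. The Grignard reagent of 4 (Mg, THF) opens propylene oxide at the terminal carbon (CuI cat., −30 °C) to give racemic (E)-heptadec-15-en-2-ol F4. Dess–Martin oxidation then gives 7, and the carbinol centre is lost on oxidation.

**Further compounds**
F1 | step 3 | diethyl 2-oxopentanedioate | CCOC(=O)C(=O)CCC(=O)OCC
F2 | step 4 | (2S)-5-oxooxolane-2-carboxylic acid | OC(=O)[C@@H]1CCC(=O)O1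
F3 | step 4 | 1-[(2S)-5-oxooxolane-2-carbonyl]-1H-benzotriazole | O=C([C@@H]1CCC(=O)O1)n1nnc2ccccc12
F4 | step 2 | (E)-heptadec-15-en-2-ol (racemic) | C/C=C/CCCCCCCCCCCCC(C)O
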